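**Strategy.** Everything rests on making the aryl ether bond O1–C8a of the upper chroman (and its twin in the lower chroman) last, from a ring A that is not yet aromatic. Because each ring A carries its hydroxyl at C7, para to C4a, it can be held as a 4-alkylphenol whose two ortho carbons are equivalent, oxidised to a 4-hydroxycyclohexa-2,5-dienone. In one operation the side-chain primary alcohols add to the dienone β-carbons and water is lost, closing both pyran rings and regenerating both 7-hydroxy arenes. The precursor is an acyclic bis(p-quinol) diol, built by two Evans alkylations around a differentiated ring C benzaldehyde.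

Key step: step 19

Remark: chroman numbering (O1, C2, C3, C4, C4a, C5 to C8, C8a) is used for both isoflavan units; "upper" is the 4-aryl chroman, "lower" the chroman-3-yl unit, ring A the benzo ring of each chroman, ring B the dimethoxyphenol ring, ring C the central benzene ring. Compounds 1, 5, 8, 13 and 24 are taken as catalogue compounds.

## Route

Step 1
Reactants: 1 1-(2-hydroxy-4,5-dimethoxyphenyl)ethan-1-one
Product: 2 1-[2-(benzyloxy)-4,5-dimethoxyphenyl]ethan-1-one
Conditions: BnBr, K2CO3, DMF, 60 °C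
Reagents that add atoms: benzyl bromide (BrCc1ccccc1)
Why: Williamson etherification of the chelated phenol should give the ring B benzyl ether, which is inert to every later step and is removed only by the final hydrogenolysis.

Step 2
Reactants: 2 1-[2-(benzyloxy)-4,5-dimethoxyphenyl]ethan-1-one
Product: 4 2-[2-(benzyloxy)-4,5-dimethoxyphenyl]acetic acid, via thiomorpholide 3 (not isolated)
Conditions: S8, morpholine, 130 °C; then KOH, EtOH/H2O, reflux; HCl work-up
Reagents that add atoms: potassium hydroxide ([K+].[OH-]); water (O)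
Why: The Willgerodt–Kindler reaction should move the oxidised carbon to the chain end as thioamide 3, and alkaline hydrolysis then gives the arylacetic acid while the aryl ethers are untouched.

Step 3
Reactants: 4 2-[2-(benzyloxy)-4,5-dimethoxyphenyl]acetic acid; 5 (4R)-4-benzyl-1,3-oxazolidin-2-one
Product: 7 (4R)-4-benzyl-3-{2-[2-(benzyloxy)-4,5-dimethoxyphenyl]acetyl}-1,3-oxazolidin-2-one (ring B imide), via mixed anhydride 6 (not isolated)
Conditions: PivCl, Et3N, THF, −20 °C; then 5, LiCl, rt
Reagents that add atoms: none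
Why: N-acylation of the oxazolidinone by the pivalic mixed anhydride under LiCl/Et3N activation should attach the Evans auxiliary without strong base.

Step 4
Reactants: 8 2-(3,5-dihydroxyphenyl)acetic acid
Product: 10 2-[3,5-bis(benzyloxy)phenyl]acetic acid, via benzyl ester 9 (not isolated)
Conditions: BnBr, K2CO3, DMF, 60 °C; then NaOH, MeOH/H2O, 60 °C; HCl work-up
Reagents that add atoms: benzyl bromide (BrCc1ccccc1); sodium hydroxide ([Na+].[OH-])
Why: Exhaustive benzylation followed by saponification of the benzyl ester in the same flask should give the symmetric ring C acid, whose two equivalent benzyloxy groups are told apart later through the aldehyde.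

Step 5
Reactants: 10 2-[3,5-bis(benzyloxy)phenyl]acetic acid; 5 (4R)-4-benzyl-1,3-oxazolidin-2-one
Product: 12 (4R)-4-benzyl-3-{2-[3,5-bis(benzyloxy)phenyl]acetyl}-1,3-oxazolidin-2-one (ring C imide), via mixed anhydride 11 (not isolated)
Conditions: PivCl, Et3N, THF, −20 °C; then 5, LiCl, rt
Reagents that add atoms: none
Why: The same mixed-anhydride N-acylation as in step 3 should load the ring C arylacetyl unit onto the auxiliary.

Step 6
Reactants: 13 4-methylphenol
Product: 14 triisopropyl(4-methylphenoxy)silane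
Conditions: iPr3SiCl, imidazole, DMF, rt
Reagents that add atoms: chlorotriisopropylsilane (CC(C)[Si](Cl)(C(C)C)C(C)C)
Why: Silylation of the phenol gives an aryl silyl ether robust enough for the formylation and carbonate steps yet removable by fluoride.

Step 7
Reactants: 14 triisopropyl(4-methylphenoxy)silane
Product: 15 [4-(bromomethyl)phenoxy]triisopropylsilane
Conditions: NBS, AIBN (cat.), PhCF3, 80 °C
Reagents that add atoms: N-bromosuccinimide (O=C1CCC(=O)N1Br)
Why: Wohl–Ziegler radical bromination should functionalise the only benzylic position and leave the silyl ether alone.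

Step 8
Reactants: 12 ring C imide; 15 [4-(bromomethyl)phenoxy]triisopropylsilane
Product: 17 (4R)-4-benzyl-3-{(2R)-2-[3,5-bis(benzyloxy)phenyl]-3-[4-(triisopropylsilyloxy)phenyl]propanoyl}-1,3-oxazolidin-2-one, via sodium enolate 16 (not isolated)
Conditions: NaN(SiMe3)2, THF, −78 °C; then 15, −78 to −40 °C
Reagents that add atoms: none
Why: Evans alkylation: the chelated (Z)-sodium enolate 16 is attacked by the benzylic bromide on the face opposite the auxiliary benzyl group, which should set the (R) centre that becomes C3 of the lower chroman.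

Step 9
Reactants: 17 alkylated ring C imide
Product: 18 (2R)-2-[3,5-bis(benzyloxy)phenyl]-3-[4-(triisopropylsilyloxy)phenyl]propan-1-ol
Conditions: LiBH4, H2O (1 equiv), Et2O, 0 °C
Reagents that add atoms: none
Why: Reductive removal of the Evans auxiliary by hydride attack on the exocyclic carbonyl should give the primary alcohol (future lower C2–O1) without epimerisation.

Step 10
Reactants: 18 lower-unit alcohol
Product: 19 tert-butyldiphenylsilyl ether of 18
Conditions: tBuPh2SiCl, imidazole, DMF, rt
Reagents that add atoms: tert-butyl(chloro)diphenylsilane (CC(C)(C)[Si](Cl)(c1ccccc1)c1ccccc1)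
Why: Silylation masks the primary alcohol so that it neither reacts with the formylating reagent nor captures the benzylic cation of step 15 as an isochroman.

Step 11
Reactants: 19 silyl ether
Product: 21 2,4-bis(benzyloxy)-6-{(2R)-1-[(tert-butyldiphenylsilyl)oxy]-3-[4-(triisopropylsilyloxy)phenyl]propan-2-yl}benzaldehyde, via iminium chloride 20 (not isolated)
Conditions: POCl3, DMF, 0 to 50 °C; then NaOAc, H2O
Reagents that add atoms: N,N-dimethylformamide (CN(C)C=O); water (O)
Why: Vilsmeier–Haack formylation should occur on the bis(benzyloxy) ring at one of the two equivalent positions next to the alkyl branch (ortho to one ether and para to the other; the position between the two ethers is the less reactive one in 5-alkylresorcinol diethers), while the mono-oxygenated silyloxyphenyl ring and the silyl ethers are left alone.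

Step 12
Reactants: 21 bis(benzyloxy) aldehyde
Product: 22 4-(benzyloxy)-2-hydroxy-6-{(2R)-1-[(tert-butyldiphenylsilyl)oxy]-3-[4-(triisopropylsilyloxy)phenyl]propan-2-yl}benzaldehyde
Conditions: MgBr2·OEt2, toluene/Et2O, 60 °C
Reagents that add atoms: none
Why: Chelation of MgBr2 between the formyl oxygen and the neighbouring ether oxygen should remove only the benzyl group ortho to the aldehyde, which tells the two ring C oxygens apart.

Step 13
Reactants: 22 hydroxy aldehyde
Product: 23 4-(benzyloxy)-2-methoxy-6-{(2R)-1-[(tert-butyldiphenylsilyl)oxy]-3-[4-(triisopropylsilyloxy)phenyl]propan-2-yl}benzaldehyde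
Conditions: MeI, K2CO3, acetone, 50 °C
Reagents that add atoms: iodomethane (CI)
Why: Williamson methylation of the hydrogen-bonded phenol should install the ring C methoxy group ortho to the carbon that becomes C4.

Step 14
Reactants: 23 ring C aldehyde; 24 (4-bromophenoxy)(tert-butyl)dimethylsilane
Product: 27 diarylmethyl acetate (both epimers at the acetoxy carbon), via arylmagnesium bromide 25 (not isolated), via bromomagnesium alkoxide 26 (not isolated)
Conditions: 24, Mg, THF, 40 °C; then 23, −40 to 0 °C; then Ac2O, DMAP (cat.), 0 °C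
Reagents that add atoms: acetic anhydride (CC(=O)OC(C)=O)
Why: Grignard addition to the hindered aldehyde and acetylation of the alkoxide in the same flask should give an ionisable diarylmethyl acetate whose carbinol configuration is irrelevant because it is lost in the next step.

Step 15
Reactants: 7 ring B imide; 27 diarylmethyl acetate
Product: 29 coupled imide with (2R,3S) configuration at the new centres C3 and C4, via chlorotitanium enolate 28 (not isolated)
Conditions: 7, TiCl4, iPr2NEt, CH2Cl2, −78 °C; then 27, −78 to −20 °C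
Reagents that add atoms: none
Why: SN1-type alkylation of the chelated (Z)-chlorotitanium enolate of an Evans imide by the doubly stabilised diarylmethyl cation released from 27 (which has no β-hydrogen and cannot eliminate) should form C3–C4, with C3 set by attack on the enolate face remote from the auxiliary benzyl group and C4 expected from an open staggered transition state in which the C4 hydrogen points into the crowded sector between ring B and the titanium-bound oxygen and the 2,6-disubstituted ring C aryl lies anti to the enolate carbonyl carbon; this second element is the least secure stereochemical point of the route.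

Step 16
Reactants: 29 coupled imide
Product: 30 (2R,3S)-primary alcohol still carrying the three silyl ethers
Conditions: LiBH4, H2O (1 equiv), THF/Et2O, 0 °C to rt
Reagents that add atoms: none
Why: Reductive removal of the auxiliary should give the primary alcohol that becomes upper C2–O1, and C3 is not deprotonated under these conditions.

Step 17
Reactants: 30 tris-silyl alcohol
Product: 31 (2R,3S)-2-[2-(benzyloxy)-4,5-dimethoxyphenyl]-3-{4-(benzyloxy)-2-[(2R)-1-hydroxy-3-(4-hydroxyphenyl)propan-2-yl]-6-methoxyphenyl}-3-(4-hydroxyphenyl)propan-1-ol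
Conditions: Bu4NF, AcOH, THF, rt to 40 °C
Reagents that add atoms: none
Why: Fluoride should cleave the two aryl silyl ethers and the primary silyl ether in one operation, freeing exactly the two phenols and two alcohols needed for the ring closures while the benzyl ethers on rings B and C stay on and acetic acid buffers the phenoxides against air oxidation.

Step 18
Reactants: 31 bis-phenol diol
Product: 33 bis(p-quinol) diol, via bis(hydroperoxide) 32 (not isolated)
Conditions: KHSO5 (as 2KHSO5·KHSO4·K2SO4), NaHCO3, MeCN/H2O, rt; then Na2S2O3, H2O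
Reagents that add atoms: potassium peroxymonosulfate ([K+].[O-]OS(O)(=O)=O)
Why: Singlet oxygen released from KHSO5 under bicarbonate should add across each para-alkylphenol to give the 4-hydroperoxy dienones 32 (oxidative dearomatisation as used for tyrosol-type phenols) and thiosulfate then reduces the O–O bonds; unlike an iodine-based oxidant this reagent leaves the free side-chain alcohols uninvolved, and all other phenols are benzyl-protected.

Step 19
Reactants: 33 bis(p-quinol) diol
Product: 35 (3R,4S)-3-[2-(benzyloxy)-4,5-dimethoxyphenyl]-4-{4-(benzyloxy)-2-[(3R)-7-hydroxy-3,4-dihydro-2H-chromen-3-yl]-6-methoxyphenyl}-3,4-dihydro-2H-chromen-7-ol, via bis(oxa-Michael) adduct 34 (not isolated)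
Conditions: DBU (20 mol %), CH2Cl2, 0 °C to rt; then p-TsOH·H2O (50 mol %), 40 °C
Reagents that add atoms: none
Why: Catalytic DBU lets each primary alkoxide add to a β-carbon of its cross-conjugated dienone (intramolecular oxa-Michael addition, 6-exo-trig for both rings, the new bond being O1–C8a of each future chroman) to give the hexahydrochromen-7-one adduct 34; acid then enolises each ketone, ionises the tertiary C4a hydroxyl, and loss of the C8a proton from the arenium-type ion restores the benzene ring with the former carbonyl as the 7-OH. The closest known reaction types are the oxa-Michael cyclisation of hydroxyalkyl p-quinols and the dehydrative rearomatisation of p-quinol Michael adducts to meta-functionalised phenols. No new stereocentre survives: the ring-fusion centres C4a and C8a made in the cyclisation are erased on aromatisation, so the two diastereotopic β-carbons and both ring-fusion geometries converge on one product, and C3, C4 and the lower C3 are neither enolisable nor ionised. The selectivity needed is conjugate addition over acid-induced loss of the benzylic C4 substituent from the upper quinol; it is secured by completing the base-mediated cyclisation before any acid is added, because the cyclised enone can no longer aromatise by C–C cleavage. The substrate feature that makes this work is the 7-OH para to C4a, which renders C8a and C5 of the phenol precursor equivalent.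

Step 20
Reactants: 35 bis-chroman dibenzyl ether
Product: 36 (3R,4S)-3-(2-hydroxy-4,5-dimethoxyphenyl)-4-{4-hydroxy-2-[(3R)-7-hydroxy-3,4-dihydro-2H-chromen-3-yl]-6-methoxyphenyl}-3,4-dihydro-2H-chromen-7-ol (target)
Conditions: H2 (1 atm), Pd/C, EtOAc/MeOH, rt
Reagents that add atoms: none
Why: Hydrogenolysis of the two benzyl aryl ethers should free the ring B and ring C phenols, and since no stereocentre carries a benzylic C–O bond, C3, C4 and the lower C3 are unaffected.

## Compound list

1 | 1-(2-hydroxy-4,5-dimethoxyphenyl)ethan-1-one | CC(=O)c1cc(OC)c(OC)cc1O | starting material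
2 | 1-[2-(benzyloxy)-4,5-dimethoxyphenyl]ethan-1-one | CC(=O)c1cc(OC)c(OC)cc1OCc1ccccc1 | intermediate
3 | 2-[2-(benzyloxy)-4,5-dimethoxyphenyl]-1-(morpholin-4-yl)ethane-1-thione | S=C(Cc1cc(OC)c(OC)cc1OCc1ccccc1)N1CCOCC1 | intermediate
4 | 2-[2-(benzyloxy)-4,5-dimethoxyphenyl]acetic acid | OC(=O)Cc1cc(OC)c(OC)cc1OCc1ccccc1 | intermediate
5 | (4R)-4-benzyl-1,3-oxazolidin-2-one | O=C1N[C@H](Cc2ccccc2)CO1 | starting material
6 | 2-[2-(benzyloxy)-4,5-dimethoxyphenyl]acetic pivalic anhydride | CC(C)(C)C(=O)OC(=O)Cc1cc(OC)c(OC)cc1OCc1ccccc1 | intermediate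
7 | (4R)-4-benzyl-3-{2-[2-(benzyloxy)-4,5-dimethoxyphenyl]acetyl}-1,3-oxazolidin-2-one | O=C(Cc1cc(OC)c(OC)cc1OCc1ccccc1)N1[C@H](Cc2ccccc2)COC1=O | intermediate
8 | 2-(3,5-dihydroxyphenyl)acetic acid | OC(=O)Cc1cc(O)cc(O)c1 | starting material
9 | benzyl 2-[3,5-bis(benzyloxy)phenyl]acetate | O=C(Cc1cc(OCc2ccccc2)cc(OCc2ccccc2)c1)OCc1ccccc1 | intermediate
10 | 2-[3,5-bis(benzyloxy)phenyl]acetic acid | OC(=O)Cc1cc(OCc2ccccc2)cc(OCc2ccccc2)c1 | intermediate
11 | 2-[3,5-bis(benzyloxy)phenyl]acetic pivalic anhydride | CC(C)(C)C(=O)OC(=O)Cc1cc(OCc2ccccc2)cc(OCc2ccccc2)c1 | intermediate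
12 | (4R)-4-benzyl-3-{2-[3,5-bis(benzyloxy)phenyl]acetyl}-1,3-oxazolidin-2-one | O=C(Cc1cc(OCc2ccccc2)cc(OCc2ccccc2)c1)N1[C@H](Cc2ccccc2)COC1=O | intermediate
13 | 4-methylphenol | Cc1ccc(O)cc1 | starting material
14 | triisopropyl(4-methylphenoxy)silane | Cc1ccc(O[Si](C(C)C)(C(C)C)C(C)C)cc1 | intermediate
15 | [4-(bromomethyl)phenoxy]triisopropylsilane | BrCc1ccc(O[Si](C(C)C)(C(C)C)C(C)C)cc1 | intermediate
16 | sodium (Z)-enolate of 12 | [Na+].[O-]/C(=C\c1cc(OCc2ccccc2)cc(OCc2ccccc2)c1)N1[C@H](Cc2ccccc2)COC1=O | intermediate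
17 | (4R)-4-benzyl-3-{(2R)-2-[3,5-bis(benzyloxy)phenyl]-3-[4-(triisopropylsilyloxy)phenyl]propanoyl}-1,3-oxazolidin-2-one | O=C([C@H](Cc1ccc(O[Si](C(C)C)(C(C)C)C(C)C)cc1)c1cc(OCc2ccccc2)cc(OCc2ccccc2)c1)N1[C@H](Cc2ccccc2)COC1=O | intermediate
18 | (2R)-2-[3,5-bis(benzyloxy)phenyl]-3-[4-(triisopropylsilyloxy)phenyl]propan-1-ol | OC[C@H](Cc1ccc(O[Si](C(C)C)(C(C)C)C(C)C)cc1)c1cc(OCc2ccccc2)cc(OCc2ccccc2)c1 | intermediate
19 | {(2R)-2-[3,5-bis(benzyloxy)phenyl]-3-[4-(triisopropylsilyloxy)phenyl]propoxy}(tert-butyl)diphenylsilane | CC(C)(C)[Si](OC[C@H](Cc1ccc(O[Si](C(C)C)(C(C)C)C(C)C)cc1)c1cc(OCc2ccccc2)cc(OCc2ccccc2)c1)(c1ccccc1)c1ccccc1 | intermediate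
20 | dimethyliminium chloride of aldehyde 21 (Vilsmeier iminium salt, iminium carbon ortho to the side chain) | C[N+](C)=Cc1c(OCc2ccccc2)cc(OCc2ccccc2)cc1[C@H](CO[Si](c1ccccc1)(c1ccccc1)C(C)(C)C)Cc1ccc(O[Si](C(C)C)(C(C)C)C(C)C)cc1.[Cl-] | intermediate
21 | 2,4-bis(benzyloxy)-6-{(2R)-1-[(tert-butyldiphenylsilyl)oxy]-3-[4-(triisopropylsilyloxy)phenyl]propan-2-yl}benzaldehyde | O=Cc1c(OCc2ccccc2)cc(OCc2ccccc2)cc1[C@H](CO[Si](c1ccccc1)(c1ccccc1)C(C)(C)C)Cc1ccc(O[Si](C(C)C)(C(C)C)C(C)C)cc1 | intermediate
22 | 4-(benzyloxy)-2-hydroxy-6-{(2R)-1-[(tert-butyldiphenylsilyl)oxy]-3-[4-(triisopropylsilyloxy)phenyl]propan-2-yl}benzaldehyde | O=Cc1c(O)cc(OCc2ccccc2)cc1[C@H](CO[Si](c1ccccc1)(c1ccccc1)C(C)(C)C)Cc1ccc(O[Si](C(C)C)(C(C)C)C(C)C)cc1 | intermediate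
23 | 4-(benzyloxy)-2-methoxy-6-{(2R)-1-[(tert-butyldiphenylsilyl)oxy]-3-[4-(triisopropylsilyloxy)phenyl]propan-2-yl}benzaldehyde | O=Cc1c(OC)cc(OCc2ccccc2)cc1[C@H](CO[Si](c1ccccc1)(c1ccccc1)C(C)(C)C)Cc1ccc(O[Si](C(C)C)(C(C)C)C(C)C)cc1 | intermediate
24 | (4-bromophenoxy)(tert-butyl)dimethylsilane | CC(C)(C)[Si](C)(C)Oc1ccc(Br)cc1 | starting material
25 | {4-[(tert-butyldimethylsilyl)oxy]phenyl}magnesium bromide | CC(C)(C)[Si](C)(C)Oc1ccc([Mg]Br)cc1 | intermediate
26 | bromomagnesium alkoxide of the diarylmethanol from 23 and 25 (both epimers at the carbinol carbon) | Br[Mg]OC(c1ccc(O[Si](C)(C)C(C)(C)C)cc1)c1c(OC)cc(OCc2ccccc2)cc1[C@H](CO[Si](c1ccccc1)(c1ccccc1)C(C)(C)C)Cc1ccc(O[Si](C(C)C)(C(C)C)C(C)C)cc1 | intermediate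
27 | [4-(benzyloxy)-2-methoxy-6-{(2R)-1-[(tert-butyldiphenylsilyl)oxy]-3-[4-(triisopropylsilyloxy)phenyl]propan-2-yl}phenyl]{4-[(tert-butyldimethylsilyl)oxy]phenyl}methyl acetate (both epimers at the acetoxy carbon) | CC(=O)OC(c1ccc(O[Si](C)(C)C(C)(C)C)cc1)c1c(OC)cc(OCc2ccccc2)cc1[C@H](CO[Si](c1ccccc1)(c1ccccc1)C(C)(C)C)Cc1ccc(O[Si](C(C)C)(C(C)C)C(C)C)cc1 | intermediate
28 | trichlorotitanium (Z)-enolate of 7 | Cl[Ti](Cl)(Cl)O/C(=C\c1cc(OC)c(OC)cc1OCc1ccccc1)N1[C@H](Cc2ccccc2)COC1=O | intermediate
29 | (4R)-4-benzyl-3-[(2R,3S)-2-[2-(benzyloxy)-4,5-dimethoxyphenyl]-3-[4-(benzyloxy)-2-methoxy-6-{(2R)-1-[(tert-butyldiphenylsilyl)oxy]-3-[4-(triisopropylsilyloxy)phenyl]propan-2-yl}phenyl]-3-{4-[(tert-butyldimethylsilyl)oxy]phenyl}propanoyl]-1,3-oxazolidin-2-one | O=C([C@@H](c1cc(OC)c(OC)cc1OCc1ccccc1)[C@@H](c1ccc(O[Si](C)(C)C(C)(C)C)cc1)c1c(OC)cc(OCc2ccccc2)cc1[C@H](CO[Si](c1ccccc1)(c1ccccc1)C(C)(C)C)Cc1ccc(O[Si](C(C)C)(C(C)C)C(C)C)cc1)N1[C@H](Cc2ccccc2)COC1=O | intermediate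
30 | (2R,3S)-2-[2-(benzyloxy)-4,5-dimethoxyphenyl]-3-[4-(benzyloxy)-2-methoxy-6-{(2R)-1-[(tert-butyldiphenylsilyl)oxy]-3-[4-(triisopropylsilyloxy)phenyl]propan-2-yl}phenyl]-3-{4-[(tert-butyldimethylsilyl)oxy]phenyl}propan-1-ol | OC[C@@H](c1cc(OC)c(OC)cc1OCc1ccccc1)[C@@H](c1ccc(O[Si](C)(C)C(C)(C)C)cc1)c1c(OC)cc(OCc2ccccc2)cc1[C@H](CO[Si](c1ccccc1)(c1ccccc1)C(C)(C)C)Cc1ccc(O[Si](C(C)C)(C(C)C)C(C)C)cc1 | intermediate
31 | (2R,3S)-2-[2-(benzyloxy)-4,5-dimethoxyphenyl]-3-{4-(benzyloxy)-2-[(2R)-1-hydroxy-3-(4-hydroxyphenyl)propan-2-yl]-6-methoxyphenyl}-3-(4-hydroxyphenyl)propan-1-ol | OC[C@@H](c1cc(OC)c(OC)cc1OCc1ccccc1)[C@@H](c1ccc(O)cc1)c1c(OC)cc(OCc2ccccc2)cc1[C@H](CO)Cc1ccc(O)cc1 | intermediate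
32 | bis(hydroperoxide): 31 in which each 4-hydroxyphenyl group has become a 1-hydroperoxy-4-oxocyclohexa-2,5-dien-1-yl group (side-chain centres unchanged in space) | OC[C@@H](c1cc(OC)c(OC)cc1OCc1ccccc1)[C@@H](C1(OO)C=CC(=O)C=C1)c1c(OC)cc(OCc2ccccc2)cc1[C@H](CO)CC1(OO)C=CC(=O)C=C1 | intermediate
33 | bis(p-quinol): 31 in which each 4-hydroxyphenyl group has become a 1-hydroxy-4-oxocyclohexa-2,5-dien-1-yl group (C3 R, lower centre R, C4 unchanged in space but R by priority) | OC[C@@H](c1cc(OC)c(OC)cc1OCc1ccccc1)[C@@H](C1(O)C=CC(=O)C=C1)c1c(OC)cc(OCc2ccccc2)cc1[C@H](CO)CC1(O)C=CC(=O)C=C1 | intermediate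
34 | bis(oxa-Michael) adduct: two 4a-hydroxy-2,3,4,4a,8,8a-hexahydrochromen-7-one units, the upper one 3-aryl-4-aryl substituted, the lower one attached through C3 to ring C (ring-fusion centres as formed, mixture) | O=C1C=CC2(O)C(C1)OC[C@@H](c1cc(OC)c(OC)cc1OCc1ccccc1)[C@@H]2c1c(OC)cc(OCc2ccccc2)cc1[C@@H]1COC2CC(=O)C=CC2(O)C1 | intermediate
35 | (3R,4S)-3-[2-(benzyloxy)-4,5-dimethoxyphenyl]-4-{4-(benzyloxy)-2-[(3R)-7-hydroxy-3,4-dihydro-2H-chromen-3-yl]-6-methoxyphenyl}-3,4-dihydro-2H-chromen-7-ol | COc1cc(OCc2ccccc2)c([C@@H]2COc3cc(O)ccc3[C@H]2c2c(OC)cc(OCc3ccccc3)cc2[C@@H]2COc3cc(O)ccc3C2)cc1OC | intermediate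
36 | (3R,4S)-3-(2-hydroxy-4,5-dimethoxyphenyl)-4-{4-hydroxy-2-[(3R)-7-hydroxy-3,4-dihydro-2H-chromen-3-yl]-6-methoxyphenyl}-3,4-dihydro-2H-chromen-7-ol | COc1cc(O)c([C@@H]2COc3cc(O)ccc3[C@H]2c2c(OC)cc(O)cc2[C@@H]2COc3cc(O)ccc3C2)cc1OC | target

## Step count and risks

Total step count: 20. Longest linear sequence: 15 steps (steps 4, 5, 8 to 20, from compound 8).

Steps most likely to fail:

1. Step 19 (key step). What may go wrong: cyclisation of the congested upper ring may stay incomplete, and acid then triggers heterolysis of the C4–C4a bond of uncyclised quinol (the benzylic substituent leaves as a cation and hydroquinone forms), or the adduct reopens by retro-Michael reaction before dehydration. Fallback: the two events are separated and the acid is removed. Setting out from 33, the DBU stage is run to completion and adduct 34 is isolated; no compound outside the list is made (F0). The two tertiary alcohols of 34 are then dehydrated with Burgess reagent (methyl N-(triethylammoniosulfonyl)carbamate) in toluene at 60 °C. This is a thermal syn-elimination across C4a–C8a, where hydroxyl and hydrogen are cis in the cis-fused adducts, and it needs no cation. The dienones so formed tautomerise to the phenols, and the route is rejoined at 35.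

2. Step 15. What may go wrong: facial discrimination at the diarylmethyl carbon in the open transition state may be poor or reversed, and the cation may be captured by the neighbouring silyl ether oxygen. Fallback: C4 is built by an aldol reaction and an arylation under 1,2-induction, setting out from 4 and 23 and returning at 31. Acid 4 is loaded as in step 3 onto (4S)-4-benzyl-1,3-oxazolidin-2-one to give the (4S)-auxiliary ring B imide F1; the boron aldol and the alkylation use opposite enolate faces, so the other auxiliary is needed for the same C3 geometry. Bu2BOTf and Et3N, then aldehyde 23 (Evans syn aldol through a Zimmerman–Traxler transition state), give the β-hydroxy imide F2. LiBH4 gives the 1,3-diol F3. In (CF3)2CHOH with excess phenol, the benzylic cation stabilised by ring C is arylated by the para position of phenol anti to ring B, the C3 hydrogen eclipsing the cation plane to avoid allylic 1,3-strain with the ortho substituents of ring C (diastereoselective Friedel–Crafts alkylation of an α-branched benzylic cation); this gives the 4-hydroxyphenyl compound F4. Bu4NF as in step 17 then gives 31.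

3. Step 18. What may go wrong: the electron-rich benzyloxy-dimethoxy ring may be over-oxidised, the tertiary hydroperoxide may eliminate toward the doubly benzylic C4 to give a quinone methide, and the hindered upper phenol may convert incompletely. Fallback: the alcohols are masked and an iodine-based oxidant is used, setting out from 31 and returning at 34. Ac2O in pyridine gives the tetraacetate F5. NH4OAc in aqueous MeOH cleaves only the two aryl acetates to give the bis-phenol diacetate F6. PhI(OAc)2 in MeCN/H2O at 0 °C gives the bis(p-quinol) diacetate F7; the acylated alcohols cannot form spiro ethers, so water adds at the para carbon. K2CO3 in MeOH removes the acetates and the alkoxides cyclise at once to 34, which is taken through the acid stage of step 19.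

Further compounds

F0 | step 19 | none | none
F1 | step 15 | (4S)-4-benzyl-3-{2-[2-(benzyloxy)-4,5-dimethoxyphenyl]acetyl}-1,3-oxazolidin-2-one | O=C(Cc1cc(OC)c(OC)cc1OCc1ccccc1)N1[C@@H](Cc2ccccc2)COC1=O
F2 | step 15 | (4S)-4-benzyl-3-[(2S,3S)-2-[2-(benzyloxy)-4,5-dimethoxyphenyl]-3-hydroxy-3-[4-(benzyloxy)-2-methoxy-6-{(2R)-1-[(tert-butyldiphenylsilyl)oxy]-3-[4-(triisopropylsilyloxy)phenyl]propan-2-yl}phenyl]propanoyl]-1,3-oxazolidin-2-one | O=C([C@@H](c1cc(OC)c(OC)cc1OCc1ccccc1)[C@H](O)c1c(OC)cc(OCc2ccccc2)cc1[C@H](CO[Si](c1ccccc1)(c1ccccc1)C(C)(C)C)Cc1ccc(O[Si](C(C)C)(C(C)C)C(C)C)cc1)N1[C@@H](Cc2ccccc2)COC1=O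
F3 | step 15 | (1S,2R)-2-[2-(benzyloxy)-4,5-dimethoxyphenyl]-1-[4-(benzyloxy)-2-methoxy-6-{(2R)-1-[(tert-butyldiphenylsilyl)oxy]-3-[4-(triisopropylsilyloxy)phenyl]propan-2-yl}phenyl]propane-1,3-diol | OC[C@@H](c1cc(OC)c(OC)cc1OCc1ccccc1)[C@H](O)c1c(OC)cc(OCc2ccccc2)cc1[C@H](CO[Si](c1ccccc1)(c1ccccc1)C(C)(C)C)Cc1ccc(O[Si](C(C)C)(C(C)C)C(C)C)cc1
F4 | step 15 | (2R,3S)-2-[2-(benzyloxy)-4,5-dimethoxyphenyl]-3-[4-(benzyloxy)-2-methoxy-6-{(2R)-1-[(tert-butyldiphenylsilyl)oxy]-3-[4-(triisopropylsilyloxy)phenyl]propan-2-yl}phenyl]-3-(4-hydroxyphenyl)propan-1-ol | OC[C@@H](c1cc(OC)c(OC)cc1OCc1ccccc1)[C@@H](c1ccc(O)cc1)c1c(OC)cc(OCc2ccccc2)cc1[C@H](CO[Si](c1ccccc1)(c1ccccc1)C(C)(C)C)Cc1ccc(O[Si](C(C)C)(C(C)C)C(C)C)cc1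
F5 | step 18 | tetraacetate of 31 (two aryl acetates, two primary alkyl acetates) | CC(=O)OC[C@@H](c1cc(OC)c(OC)cc1OCc1ccccc1)[C@@H](c1ccc(OC(C)=O)cc1)c1c(OC)cc(OCc2ccccc2)cc1[C@H](COC(C)=O)Cc1ccc(OC(C)=O)cc1
F6 | step 18 | bis(primary acetate) of 31 with both phenols free | CC(=O)OC[C@@H](c1cc(OC)c(OC)cc1OCc1ccccc1)[C@@H](c1ccc(O)cc1)c1c(OC)cc(OCc2ccccc2)cc1[C@H](COC(C)=O)Cc1ccc(O)cc1
F7 | step 18 | bis(primary acetate) of bis(p-quinol) 33 | CC(=O)OC[C@@H](c1cc(OC)c(OC)cc1OCc1ccccc1)[C@@H](C1(O)C=CC(=O)C=C1)c1c(OC)cc(OCc2ccccc2)cc1[C@H](COC(C)=O)CC1(O)C=CC(=O)C=C1
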